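## Structural features

The target (C26H32O5) is a bibenzyl carboxylic acid: a fully substituted benzene, ring A, is joined through a CH2–CH2 chain to a 4-hydroxyphenyl group, ring B. Numbered from the carboxyl-bearing carbon, ring A carries CO2H at C1, OMe at C2, a 3-methylbut-2-enyl (prenyl) group at C3, a free OH at C4, a second prenyl group at C5 and the arylethyl chain at C6. There is no stereocentre and no stereogenic double bond, so the problem is one of regiochemistry and functional-group compatibility. The C4 phenol lies between two prenyl groups and can close onto either to a 2,2-dimethylchroman under protic or Lewis acid. The trisubstituted alkenes exclude hydrogenation and strong oxidants, and the C1 carboxyl sits between two ortho substituents, so its simple alkyl esters are slow to saponify. The real difficulty is to place six different groups in a fixed order on one ring and to methylate O2 while O4 and the ring B oxygen end up free. Oxygen at C2 and C4 alternating with carbon at C3 and C5, with the carboxyl at C1 next to the chain at C6, is the pattern of a folded tetraketide. The key step uses this by forming C1–C6 through an aldol reaction of an open chain in which C3 and C5 are still sp3 carbons between carbonyl groups, and in which the carboxyl carbon and O2 are held in one 1,3-dioxin-4-one ring that marks O2 as different from O4.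

## Logic of the disconnections

17 to 16: the three O–allyl bonds (ester at C1, ether at O4, ether on ring B) are cut together. All protic groups are then masked by one group type that leaves under neutral conditions, so neither acid nor saponification is needed at the end. The forward step must reach the hindered O4 ether and leave the C-prenyl groups alone.

16 to 15: the O2–CH3 bond is cut. Methylation is placed where O2 is the only free hydroxyl, so no selectivity between oxygens is asked for. The forward step must alkylate a hydrogen-bonded phenol flanked by an ester and a prenyl group.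

15 to 14: the ester C(=O)–O bond is cut and the carboxyl carbon and O2 are rejoined through an isopropylidene acetal. This ring is what distinguishes O2 from O4. The forward step is an alkoxide opening at a carbonyl flanked by the C6 chain, and it must deliver an ester that can later be removed without hydroxide.

14 to 13: the O4–allyl bond is cut. O4 has to be capped before O2 is released. The forward step is a simple etherification of the only free phenol.

13 to 11 (through 12): the C1–C6 bond is cut with formal addition of water. Ring A disappears and an acyclic tricarbonyl chain remains whose C3 and C5 are enolizable carbons. The forward step must favour aldol closure over Claisen closure and run without acid or heat.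

11 to 6 and 10: the C5–C6 bond is cut. The chain divides into a carbon nucleophile that already holds both prenyl groups and an acyl donor that holds ring B, which makes the route convergent and means the base-sensitive tricarbonyl never has to be alkylated. The forward step needs a dianion at C5 and acylation faster than proton transfer.

10 to 9 to 7: the acyl C–N bond and the ring B O–allyl bond are cut. This leads back to a commercial phenolic acid. The forward steps are an etherification with ester cleavage and a carboxyl activation.

6 to 5 and 4: the bond from C3 to its prenyl CH2 is cut. C3 is the most acidic carbon of 5, so mild base suffices. The forward step must give C- rather than O-alkylation and stop at one alkyl group.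

5 to 3 and 4: the bond from C5 to its prenyl CH2 is cut. The forward step is a dianion alkylation that must occur at the terminal carbon only.

3 to 1 and 2: the C3–C4 bond is cut. Two commercial compounds result. The forward step is acylation of a dienolate at its γ-carbon.

## Other disconnections considered

Alternative 1: The C6–CH2 and C1–CO2H bonds are cut at once, through aryne A3 (triple bond between C1 and C6) generated from iodoaryl triflate A2. In the forward step the Grignard reagent A4 adds at C6, remote from the methoxy group, and the C1–Mg bond that results is carboxylated to give acid A1.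
- In favour: ring A is taken as an arene, so nothing has to be aromatized. The acid appears directly as CO2H, so no ester has to be cleaved; on this point the alternative is better than the chosen plan.
- Against: A2 is a hexasubstituted benzene whose preparation needs two aromatic C-prenylations, two differentiated oxygens, iodine and a triflate. C6 of A3 is flanked by the C5 prenyl group, so steric hindrance opposes the electronic bias of the methoxy group. A4 has β-hydrogens and can reduce an aryne, and the acetal groups of A1 need acid next to an ortho-prenyl phenol.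
- Comparison: convergence is equal, since ring B enters late in both. Mechanistically the chosen plan fixes substituent positions by chain connectivity and is driven by aromatization, while the alternative depends on kinetic regiocontrol at a crowded aryne. No saving in steps is expected, because A2 alone should need about as many steps as the chosen route before its key step.

Alternative 2: The C5–C6 and C2–C3 bonds are cut. The enolate of the symmetrical ketone A6 adds to the alkylidene malonate A7, and the second α-carbon then acylates on an ester to give cyclohexanedione A5.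
- In favour: the reagents are cheap and robust. Both prenyl groups come in one symmetrical building block with no enolate regiochemistry to control; here the alternative is better than the chosen plan, which needs two prenylations and cryogenic dianions. A5 is also more stable than 11.
- Against: A5 is two hydrogens short of aromatic, and the dehydrogenation must be done on a ring with no free position and in the presence of two trisubstituted alkenes. After aromatization it is O4, not the chelated O2, that alkylates first, so protection steps return. A hindered methyl ester and an acetal remain to be cleaved, and A7 has γ-hydrogens, so deconjugation competes with conjugate addition.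
- Comparison: the ring carbons are the same, formed by two bonds instead of one. The alternative ends at the wrong oxidation level where the chosen plan reaches the right one by loss of water. Oxidation, oxygen differentiation and ester hydrolysis should add back at least the steps saved.

Alternative 3: Ring A is cut into diazo ketoester A9 and ynol ether A10. Photochemical Wolff rearrangement of A9 gives vinylketene A11 (forming C1–C6). Cycloaddition with A10, four-electron ring opening and six-electron closure then form C1–C2, C3–C4 and C4–C5 and give phenol A8.
- In favour: the plan is highly convergent and every substituent position follows from fragment connectivity. O2 arrives methylated and O4 free, so steps 8 to 10 of the chosen plan would have no counterpart; on this point the alternative is clearly better.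
- Against: A10 is a sensitive, non-commercial alkoxyalkyne. A11 carries an ester on the ketene carbon and is more electrophilic and more prone to dimerize than the simple vinylketenes for which this benzannulation is established. Irradiating a substrate with an enone and two further alkenes invites isomerization and [2+2] processes. A8 is a doubly ortho-substituted methyl benzoate with an acetal on ring B.
- Comparison: the alternative is more convergent at ring A and forms four bonds in one operation. The chosen plan forms one bond by a base-mediated step with close precedent. Total step count should be comparable (about five steps to A9, about three to A10, then two deprotections), with more risk concentrated in one step.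

Key step: step 7

Remark on the chemistry: the ring B phenol is carried as an allyl ether and the carboxyl is released as an allyl ester, so that neither acid nor saponification is needed near the ortho-prenyl phenol. Both prenyl groups are placed before the tricarbonyl stage, so that 11 is never alkylated. Chain carbons are named by their ring A numbers (C1 to C6). The centres at C3 and C5 of 6, 11 and 12 are formed as mixtures, which is of no consequence.

## Steps

Step 1
Reactants: 1 2,2,6-trimethyl-1,3-dioxin-4-one; 2 1-acetylimidazole
Product: 3 2,2-dimethyl-6-(2-oxopropyl)-1,3-dioxin-4-one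
Conditions: LiN(SiMe3)2 (2 equiv), 1 (2 equiv), THF, −78 °C; 2 (1 equiv), −78 to −30 °C; aq. NH4Cl
Reagents that add atoms: none
Why: Deprotonation of the C6 methyl group of 1 gives the dienolate, which is acylated at its γ-carbon by the acyl imidazole (crossed Claisen condensation). The second equivalent of dienolate serves as base for the more acidic product, so the reaction should stop at monoacylation.

Step 2
Reactants: 3 2,2-dimethyl-6-(2-oxopropyl)-1,3-dioxin-4-one; 4 prenyl bromide (1-bromo-3-methylbut-2-ene)
Product: 5 2,2-dimethyl-6-(6-methyl-2-oxohept-5-enyl)-1,3-dioxin-4-one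
Conditions: LiN(iPr)2 (2.1 equiv), THF, −78 to −20 °C; 4 (1.0 equiv), −78 to 0 °C; aq. NH4Cl
Reagents that add atoms: none
Why: Two equivalents of amide base remove first a proton of the doubly activated CH2 and then a methyl proton. The dianion should react with one equivalent of the allylic bromide only at the more basic terminal carbon (γ-alkylation of a 1,3-dicarbonyl dianion, SN2 at the primary carbon of 4).

Step 3
Reactants: 5 2,2-dimethyl-6-(6-methyl-2-oxohept-5-enyl)-1,3-dioxin-4-one; 4 prenyl bromide
Product: 6 6-(2,10-dimethyl-6-oxoundeca-2,9-dien-5-yl)-2,2-dimethyl-1,3-dioxin-4-one (racemic)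
Conditions: K2CO3 (1.5 equiv), 4 (1.1 equiv), acetone, rt
Reagents that add atoms: none
Why: The CH2 between the ketone and the vinylogous ester carbon is the only position acidic enough for K2CO3, and C-alkylation of such a stabilized enolate by an allylic bromide is the normal course for β-dicarbonyl compounds. The new centre at C3 is formed racemic and is destroyed in step 7.

Step 4
Reactants: 7 3-(4-hydroxyphenyl)propanoic acid
Product: 9 3-[4-(prop-2-enyloxy)phenyl]propanoic acid, via allyl ester 8 (not isolated)
Conditions: allyl bromide (2.5 equiv), K2CO3 (3 equiv), DMF, rt; then 2 M NaOH, MeOH, rt; 1 M HCl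
Reagents that add atoms: allyl bromide, C=CCBr; sodium hydroxide, [Na+].[OH-]
Why: Williamson etherification of the phenoxide also esterifies the carboxylate. Saponification in the same flask then returns the acid, while the aryl allyl ether is inert to aqueous hydroxide.

Step 5
Reactants: 9 3-[4-(prop-2-enyloxy)phenyl]propanoic acid
Product: 10 1-(imidazol-1-yl)-3-[4-(prop-2-enyloxy)phenyl]propan-1-one
Conditions: 1,1′-carbonyldiimidazole (1.1 equiv), CH2Cl2, rt; cold water wash
Reagents that add atoms: 1,1′-carbonyldiimidazole, O=C(n1ccnc1)n1ccnc1
Why: Carboxyl activation with carbonyldiimidazole gives the acyl imidazole with loss of CO2 and imidazole. The wash removes free imidazole so that it cannot protonate the dianion in step 6.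

Step 6
Reactants: 6 6-(2,10-dimethyl-6-oxoundeca-2,9-dien-5-yl)-2,2-dimethyl-1,3-dioxin-4-one; 10 1-(imidazol-1-yl)-3-[4-(prop-2-enyloxy)phenyl]propan-1-one
Product: 11 2,2-dimethyl-6-{1,3-bis(3-methylbut-2-enyl)-2,4-dioxo-6-[4-(prop-2-enyloxy)phenyl]hexyl}-1,3-dioxin-4-one (mixture of diastereomers and enol tautomers)
Conditions: 6 (1.8 equiv), LiN(iPr)2 (3.7 equiv), THF, −78 to −40 °C; 10 (1.0 equiv), −78 to −40 °C; aq. NH4Cl at −40 °C; crude product used directly
Reagents that add atoms: none
Why: The base removes the C3 methine proton and then a proton of the only other α-position, C5. The terminal carbanion should attack the acyl imidazole (crossed Claisen acylation of a 1,3-dicarbonyl dianion), and the excess dianion deprotonates the product, which protects it until the quench. C3 and C5 arise as mixtures that converge in step 7.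

Step 7
Reactants: 11 2,2-dimethyl-6-{1,3-bis(3-methylbut-2-enyl)-2,4-dioxo-6-[4-(prop-2-enyloxy)phenyl]hexyl}-1,3-dioxin-4-one
Product: 13 7-hydroxy-2,2-dimethyl-6,8-bis(3-methylbut-2-enyl)-5-{2-[4-(prop-2-enyloxy)phenyl]ethyl}-1,3-benzodioxin-4-one, via aldol adduct 12 (not isolated)
Conditions: NEt3 (5 equiv), CH2Cl2, rt, 16 h
Reagents that add atoms: none
Why: NEt3 deprotonates the chain reversibly; the enolate at C5 is unproductive, whereas loss of H3 gives a dienolate spread over C4–C3–C2–C1 and the dioxinone carbonyl, whose terminal carbon C1 adds to the C6 ketone to give 12. Elimination of water across C1–C6 (E1cB through the ester dienolate) and enolization of the C4 ketone with loss of H5 should then give phenol 13, the gain in aromatic stabilization pulling the reversible aldol step forward. The closest known reaction type is the amine- or carbonate-mediated aldol cyclization–aromatization of diketo-dioxinones, and of free 3,5,7-triketo esters, to β-resorcylates. Ring A closes in a 6-(enolendo)-exo-trig mode: the dienolate carbons C1 to C4 all lie in the new ring and the C6 carbonyl oxygen stays outside it. No stereocentre is formed; the centres at C3 and C5 of 11 and those of 12 are erased, which is possible because C3 and C5 each keep one hydrogen. The selectivity needed is C1-to-C6 aldol closure over C5-to-carboxyl Claisen closure (an acylphloroglucinol) and over pyranone formation through an acylketene. The substrate secures it: the carboxyl carbon is a poorly electrophilic vinylogous carbonate in a ring that loses acetone only on strong heating, and the C6 ketone is the only other carbonyl a nucleophilic carbon can reach through a six-membered transition state. The intact acetonide also leaves O2 masked and O4 free, which steps 8 to 10 exploit.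

Step 8
Reactants: 13 7-hydroxy-2,2-dimethyl-6,8-bis(3-methylbut-2-enyl)-5-{2-[4-(prop-2-enyloxy)phenyl]ethyl}-1,3-benzodioxin-4-one
Product: 14 2,2-dimethyl-6,8-bis(3-methylbut-2-enyl)-7-(prop-2-enyloxy)-5-{2-[4-(prop-2-enyloxy)phenyl]ethyl}-1,3-benzodioxin-4-one
Conditions: allyl bromide (1.5 equiv), K2CO3 (2 equiv), DMF, rt
Reagents that add atoms: allyl bromide, C=CCBr
Why: Williamson O-allylation of the only free phenol. Both ortho positions and the para position are substituted, so C-allylation cannot compete, and the benzodioxinone is stable to K2CO3 in DMF.

Step 9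
Reactants: 14 2,2-dimethyl-6,8-bis(3-methylbut-2-enyl)-7-(prop-2-enyloxy)-5-{2-[4-(prop-2-enyloxy)phenyl]ethyl}-1,3-benzodioxin-4-one
Product: 15 prop-2-enyl 2-hydroxy-3,5-bis(3-methylbut-2-enyl)-4-(prop-2-enyloxy)-6-{2-[4-(prop-2-enyloxy)phenyl]ethyl}benzoate
Conditions: NaH (2.5 equiv), prop-2-en-1-ol (10 equiv), THF, 0 °C to rt; aq. NH4Cl
Reagents that add atoms: prop-2-en-1-ol, C=CCO
Why: NaOCH2CH=CH2 adds to the ring carbonyl of the benzodioxinone (alkoxide transesterification). The hemiketal that is released loses acetone and frees the O2 phenoxide, and the ester formed is an allyl ester, so no hindered methyl ester ever has to be hydrolysed.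

Step 10
Reactants: 15 prop-2-enyl 2-hydroxy-3,5-bis(3-methylbut-2-enyl)-4-(prop-2-enyloxy)-6-{2-[4-(prop-2-enyloxy)phenyl]ethyl}benzoate
Product: 16 prop-2-enyl 2-methoxy-3,5-bis(3-methylbut-2-enyl)-4-(prop-2-enyloxy)-6-{2-[4-(prop-2-enyloxy)phenyl]ethyl}benzoate
Conditions: MeI (3 equiv), K2CO3 (3 equiv), DMF, rt to 40 °C
Reagents that add atoms: iodomethane, CI
Why: Williamson methylation of the single free phenol. O2–H is hydrogen-bonded to the ester and flanked by a prenyl group, hence the excess of MeI and mild warming; the allyl ester is stable to anhydrous K2CO3.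

Step 11
Reactants: 16 prop-2-enyl 2-methoxy-3,5-bis(3-methylbut-2-enyl)-4-(prop-2-enyloxy)-6-{2-[4-(prop-2-enyloxy)phenyl]ethyl}benzoate
Product: 17 4-hydroxy-6-[2-(4-hydroxyphenyl)ethyl]-2-methoxy-3,5-bis(3-methylbut-2-enyl)benzoic acid
Conditions: Pd(PPh3)4 (10 mol %), morpholine (10 equiv), degassed THF, rt to 40 °C; cold aq. citric acid wash
Reagents that add atoms: none
Why: Zerovalent palladium ionizes the three allyl–oxygen bonds (ester first, then the aryl ethers) to π-allyl complexes that morpholine intercepts (Tsuji–Trost deallylation). The medium stays neutral to weakly basic, so the ortho-prenyl phenol should not cyclize, and the prenyl alkenes carry no leaving group and are untouched.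

## Compound list

1 | 2,2,6-trimethyl-1,3-dioxin-4-one | CC1=CC(=O)OC(C)(C)O1 | starting material
2 | 1-acetylimidazole | CC(=O)n1ccnc1 | starting material
3 | 2,2-dimethyl-6-(2-oxopropyl)-1,3-dioxin-4-one | CC(=O)CC1=CC(=O)OC(C)(C)O1 | intermediate
4 | prenyl bromide (1-bromo-3-methylbut-2-ene) | CC(C)=CCBr | starting material
5 | 2,2-dimethyl-6-(6-methyl-2-oxohept-5-enyl)-1,3-dioxin-4-one | CC(C)=CCCC(=O)CC1=CC(=O)OC(C)(C)O1 | intermediate
6 | 6-(2,10-dimethyl-6-oxoundeca-2,9-dien-5-yl)-2,2-dimethyl-1,3-dioxin-4-one (racemic) | CC(C)=CCCC(=O)C(CC=C(C)C)C1=CC(=O)OC(C)(C)O1 | intermediate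
7 | 3-(4-hydroxyphenyl)propanoic acid | OC(=O)CCc1ccc(O)cc1 | starting material
8 | prop-2-enyl 3-[4-(prop-2-enyloxy)phenyl]propanoate | C=CCOC(=O)CCc1ccc(OCC=C)cc1 | intermediate (not isolated)
9 | 3-[4-(prop-2-enyloxy)phenyl]propanoic acid | C=CCOc1ccc(CCC(=O)O)cc1 | intermediate
10 | 1-(imidazol-1-yl)-3-[4-(prop-2-enyloxy)phenyl]propan-1-one | C=CCOc1ccc(CCC(=O)n2ccnc2)cc1 | intermediate
11 | 2,2-dimethyl-6-{1,3-bis(3-methylbut-2-enyl)-2,4-dioxo-6-[4-(prop-2-enyloxy)phenyl]hexyl}-1,3-dioxin-4-one (mixture of diastereomers) | CC1(C)OC(=O)C=C(O1)C(CC=C(C)C)C(=O)C(CC=C(C)C)C(=O)CCc1ccc(OCC=C)cc1 | intermediate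
12 | 5-hydroxy-2,2-dimethyl-6,8-bis(3-methylbut-2-enyl)-5-{2-[4-(prop-2-enyloxy)phenyl]ethyl}-5,6-dihydro-1,3-benzodioxine-4,7(8H)-dione (mixture of diastereomers) | CC1(C)OC(=O)C2=C(O1)C(CC=C(C)C)C(=O)C(CC=C(C)C)C2(O)CCc1ccc(OCC=C)cc1 | intermediate (not isolated)
13 | 7-hydroxy-2,2-dimethyl-6,8-bis(3-methylbut-2-enyl)-5-{2-[4-(prop-2-enyloxy)phenyl]ethyl}-1,3-benzodioxin-4-one | CC1(C)OC(=O)c2c(O1)c(CC=C(C)C)c(O)c(CC=C(C)C)c2CCc1ccc(OCC=C)cc1 | intermediate
14 | 2,2-dimethyl-6,8-bis(3-methylbut-2-enyl)-7-(prop-2-enyloxy)-5-{2-[4-(prop-2-enyloxy)phenyl]ethyl}-1,3-benzodioxin-4-one | CC1(C)OC(=O)c2c(O1)c(CC=C(C)C)c(OCC=C)c(CC=C(C)C)c2CCc1ccc(OCC=C)cc1 | intermediate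
15 | prop-2-enyl 2-hydroxy-3,5-bis(3-methylbut-2-enyl)-4-(prop-2-enyloxy)-6-{2-[4-(prop-2-enyloxy)phenyl]ethyl}benzoate | C=CCOC(=O)c1c(O)c(CC=C(C)C)c(OCC=C)c(CC=C(C)C)c1CCc1ccc(OCC=C)cc1 | intermediate
16 | prop-2-enyl 2-methoxy-3,5-bis(3-methylbut-2-enyl)-4-(prop-2-enyloxy)-6-{2-[4-(prop-2-enyloxy)phenyl]ethyl}benzoate | C=CCOC(=O)c1c(OC)c(CC=C(C)C)c(OCC=C)c(CC=C(C)C)c1CCc1ccc(OCC=C)cc1 | intermediate
17 | 4-hydroxy-6-[2-(4-hydroxyphenyl)ethyl]-2-methoxy-3,5-bis(3-methylbut-2-enyl)benzoic acid | COc1c(CC=C(C)C)c(O)c(CC=C(C)C)c(CCc2ccc(O)cc2)c1C(=O)O | target

## Step count and least certain steps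

Total: 11 steps. Longest linear sequence: 9 steps (steps 1, 2, 3, 6, 7, 8, 9, 10, 11); steps 4 and 5 make the acyl donor.

Step 7 (key step). The aldol addition may be slow because the C6 ketone is flanked by the branched C5, so retro-Claisen cleavage of the 2-substituted 1,3-diketone could compete or the sequence could stall before dehydration. The fallback removes the C5 substituent from the chain and puts it on the arene afterwards. It sets out from 3 and returns at 13. Compound 3 would be prenylated at its central carbon with 4 (K2CO3, acetone) to give 2,2-dimethyl-6-(6-methyl-2-oxohept-5-en-3-yl)-1,3-dioxin-4-one F1. Its dianion (LiN(iPr)2) would be acylated with 10 to give 2,2-dimethyl-6-{1-(3-methylbut-2-enyl)-2,4-dioxo-6-[4-(prop-2-enyloxy)phenyl]hexyl}-1,3-dioxin-4-one F2. NEt3 would cyclize this to 7-hydroxy-2,2-dimethyl-8-(3-methylbut-2-enyl)-5-{2-[4-(prop-2-enyloxy)phenyl]ethyl}-1,3-benzodioxin-4-one F3. Deprotonation with NaH in toluene and C-alkylation with 4 at the only free ring position, ortho to the oxygen, would then give 13.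

Step 6. Proton transfer from the enolizable acyl imidazole to the dianion may outrun acylation, or a second acylation may follow. The fallback replaces the Claisen acylation by aldol addition and oxidation. It sets out from 10 and 6 and returns at 11. Reduction of 10 with iBu2AlH at −78 °C would give 3-[4-(prop-2-enyloxy)phenyl]propanal F4. Addition of the dianion of 6 to this aldehyde would give 6-{4-hydroxy-1,3-bis(3-methylbut-2-enyl)-2-oxo-6-[4-(prop-2-enyloxy)phenyl]hexyl}-2,2-dimethyl-1,3-dioxin-4-one F5. Oxidation with Dess–Martin periodinane would then give 11.

Step 2. Proton exchange between product and dianion may lead to a second alkylation or to alkylation at the central carbon. The fallback brings this prenyl group in with the acyl unit. It sets out from 1 and returns at 5. Commercial 5-methylhex-4-enoic acid F6 would be converted with 1,1′-carbonyldiimidazole into 1-(imidazol-1-yl)-5-methylhex-4-en-1-one F7, which would acylate the dienolate of 1 under the conditions of step 1 to give 5.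

Step 3. Alkylation at the enol oxygen, at the ring carbon of the delocalized enolate, or twice at C3 may compete. The fallback changes the electrophile to a π-allyl complex. It sets out from 5 and returns at 6. Compound 5 would be treated with 3-methylbut-2-enyl acetate, Pd(PPh3)4 and K2CO3 in THF (Tsuji–Trost allylation), in which the soft enolate should attack the unsubstituted terminus of the π-prenyl complex through carbon. This fallback makes no new compound (entry F0).

Step 9. Attack of the alkoxide at the carbonyl flanked by the C6 chain may be slow, giving incomplete opening or partial hydrolysis. The fallback separates opening from esterification. It sets out from 14 and returns at 15. Hydrolysis with KOH in aqueous DMSO at 60 °C would give 2-hydroxy-3,5-bis(3-methylbut-2-enyl)-4-(prop-2-enyloxy)-6-{2-[4-(prop-2-enyloxy)phenyl]ethyl}benzoic acid F8. Alkylation of its carboxylate with allyl bromide and KHCO3 in DMF, which leaves the hydrogen-bonded phenol alone, would then give 15.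

## Further compounds

F1 | step 7 | 2,2-dimethyl-6-(6-methyl-2-oxohept-5-en-3-yl)-1,3-dioxin-4-one (racemic) | CC(=O)C(CC=C(C)C)C1=CC(=O)OC(C)(C)O1
F2 | step 7 | 2,2-dimethyl-6-{1-(3-methylbut-2-enyl)-2,4-dioxo-6-[4-(prop-2-enyloxy)phenyl]hexyl}-1,3-dioxin-4-one (racemic) | CC1(C)OC(=O)C=C(O1)C(CC=C(C)C)C(=O)CC(=O)CCc1ccc(OCC=C)cc1
F3 | step 7 | 7-hydroxy-2,2-dimethyl-8-(3-methylbut-2-enyl)-5-{2-[4-(prop-2-enyloxy)phenyl]ethyl}-1,3-benzodioxin-4-one | CC1(C)OC(=O)c2c(O1)c(CC=C(C)C)c(O)cc2CCc1ccc(OCC=C)cc1
F4 | step 6 | 3-[4-(prop-2-enyloxy)phenyl]propanal | C=CCOc1ccc(CCC=O)cc1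
F5 | step 6 | 6-{4-hydroxy-1,3-bis(3-methylbut-2-enyl)-2-oxo-6-[4-(prop-2-enyloxy)phenyl]hexyl}-2,2-dimethyl-1,3-dioxin-4-one (mixture of diastereomers) | CC1(C)OC(=O)C=C(O1)C(CC=C(C)C)C(=O)C(CC=C(C)C)C(O)CCc1ccc(OCC=C)cc1
F6 | step 2 | 5-methylhex-4-enoic acid | CC(C)=CCCC(=O)O
F7 | step 2 | 1-(imidazol-1-yl)-5-methylhex-4-en-1-one | CC(C)=CCCC(=O)n1ccnc1
F0 | step 3 | none | none
F8 | step 9 | 2-hydroxy-3,5-bis(3-methylbut-2-enyl)-4-(prop-2-enyloxy)-6-{2-[4-(prop-2-enyloxy)phenyl]ethyl}benzoic acid | OC(=O)c1c(O)c(CC=C(C)C)c(OCC=C)c(CC=C(C)C)c1CCc1ccc(OCC=C)cc1
A1 | alternative 1 | 2-methoxy-4-(methoxymethoxy)-6-{2-[4-(methoxymethoxy)phenyl]ethyl}-3,5-bis(3-methylbut-2-enyl)benzoic acid | COc1c(CC=C(C)C)c(OCOC)c(CC=C(C)C)c(CCc2ccc(OCOC)cc2)c1C(=O)O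
A2 | alternative 1 | 2-iodo-3-methoxy-5-(methoxymethoxy)-4,6-bis(3-methylbut-2-enyl)phenyl trifluoromethanesulfonate | COc1c(I)c(OS(=O)(=O)C(F)(F)F)c(CC=C(C)C)c(OCOC)c1CC=C(C)C
A3 | alternative 1 | 3-methoxy-5-(methoxymethoxy)-4,6-bis(3-methylbut-2-enyl)-1,2-didehydrobenzene | COC1=C(CC=C(C)C)C(OCOC)=C(CC=C(C)C)C#C1
A4 | alternative 1 | 2-[4-(methoxymethoxy)phenyl]ethylmagnesium bromide | COCOc1ccc(CC[Mg]Br)cc1
A5 | alternative 2 | methyl 6-{2-[4-(methoxymethoxy)phenyl]ethyl}-3,5-bis(3-methylbut-2-enyl)-2,4-dioxocyclohexane-1-carboxylate (mixture of diastereomers and enol tautomers) | COC(=O)C1C(=O)C(CC=C(C)C)C(=O)C(CC=C(C)C)C1CCc1ccc(OCOC)cc1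
A6 | alternative 2 | 2,10-dimethylundeca-2,9-dien-6-one | CC(C)=CCCC(=O)CCC=C(C)C
A7 | alternative 2 | dimethyl 2-{3-[4-(methoxymethoxy)phenyl]propylidene}propanedioate | COC(=O)C(=CCCc1ccc(OCOC)cc1)C(=O)OC
A8 | alternative 3 | methyl 4-hydroxy-2-methoxy-6-{2-[4-(methoxymethoxy)phenyl]ethyl}-3,5-bis(3-methylbut-2-enyl)benzoate | COC(=O)c1c(OC)c(CC=C(C)C)c(O)c(CC=C(C)C)c1CCc1ccc(OCOC)cc1
A9 | alternative 3 | methyl 2-diazo-4-{2-[4-(methoxymethoxy)phenyl]ethyl}-8-methyl-3-oxonona-4,7-dienoate (alkene geometry at C4 not defined) | COC(=O)C(=[N+]=[N-])C(=O)C(CCc1ccc(OCOC)cc1)=CCC=C(C)C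
A10 | alternative 3 | 1-methoxy-5-methylhex-4-en-1-yne | COC#CCC=C(C)C
A11 | alternative 3 | methyl 3-{2-[4-(methoxymethoxy)phenyl]ethyl}-7-methyl-2-(oxomethylidene)octa-3,6-dienoate | COC(=O)C(=C=O)C(CCc1ccc(OCOC)cc1)=CCC=C(C)C
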